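**Retrosynthetic overview**
1. Disconnection at C13–C14 (Suzuki) and C7–C8 (Stille) gives three pieces: lactone stannane 6 (C1–C7), iodide/boronate linchpin 16 (C8–C13) and oxane iodide 30 (C14–C24).
2. Enabling feature: in the oxane ring (O17, C17, C18, C19, C20, C21) the ring oxygen sits on C17, next to the exocyclic carbinol C16–OH. Ring carbon C21 carries O17, H and a propenyl group, so it is a crotonaldehyde carbon at acetal level, and O16 and O17 can both be hung on C21 as a 2-propenyl-1,3-dioxolane.
3. Key step: acid converts this dioxolane (23, bearing a C19=C20 Z-olefin) into the oxane by a Prins cyclisation. One operation forms the C20–C21 and C19–O bonds, relays three stereocentres (C19, C20, C21) from C17 and releases C16–OH; C19 is then inverted by SN2 (Mitsunobu).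
4. C15–C19, with both the C16 and C17 stereocentres, are C5–C1 of 2-deoxy-L-ribose (anomeric carbon = C19). Crotonaldehyde is first the diol protecting group and then C21–C24.
5. Ring order: the dihydropyranone first (RCM, step 5); the temporary pyranose and dioxolane rings are opened again (steps 14 and 17); the oxane last (step 17).

Key step: step 17

Remark on the chemistry: chain atoms are numbered C1 (lactone C=O) to C24 (propenyl CH3), and O16/O17 are the oxygens on C16/C17. The acetal carbon of 20–23 and the anomeric carbon of 18 and 20 are epimer mixtures. This has no consequence, because both carbons become sp2 (steps 14 and 17). 2-Deoxy-L-ribose is taken as a commercial sugar.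

Step 1
Reactants: 1 prop-2-yn-1-ol
Product: 2 (E)-3-(tributylstannyl)prop-2-en-1-ol
Conditions: Bu3SnH, AIBN (cat.), neat, 80 °C
Reagents that add atoms: tributyltin hydride CCCC[SnH](CCCC)CCCC
Why: Radical hydrostannation of the terminal alkyne under equilibrating conditions should funnel the adducts to the thermodynamic (E)-β-stannyl allylic alcohol (future C6=C7).

Step 2
Reactants: 2 (E)-3-(tributylstannyl)prop-2-en-1-ol
Product: 3 (E)-3-(tributylstannyl)prop-2-enal
Conditions: activated MnO2, CH2Cl2, rt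
Reagents that add atoms: none
Why: Allylic alcohol oxidation with MnO2 is neutral and should leave the acid-sensitive C–Sn bond and the E geometry untouched.

Step 3
Reactants: 3 (E)-3-(tributylstannyl)prop-2-enal
Product: 4 (1E,3S)-1-(tributylstannyl)hexa-1,5-dien-3-ol
Conditions: allylSnBu3, (S)-BINOL (20 mol %), Ti(OiPr)4 (10 mol %), 4 Å MS, CH2Cl2, −20 °C; aq NaHCO3
Reagents that add atoms: allyltributylstannane C=CC[Sn](CCCC)(CCCC)CCCC
Why: Keck catalytic asymmetric allylation, in which the (S)-BINOL–Ti(IV) complex shields one aldehyde face so that allyl transfer should give the (S)-carbinol (future C5), the same sense as for other aldehydes whose substituent outranks allyl.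

Step 4
Reactants: 4 (1E,3S)-1-(tributylstannyl)hexa-1,5-dien-3-ol
Product: 5 (1E,3S)-1-(tributylstannyl)hexa-1,5-dien-3-yl prop-2-enoate
Conditions: acryloyl chloride, Et3N, CH2Cl2, 0 °C
Reagents that add atoms: acryloyl chloride C=CC(=O)Cl
Why: Amine-mediated O-acylation of the secondary alcohol touches no stereocentre and installs C1–C2.

Step 5
Reactants: 5 (1E,3S)-1-(tributylstannyl)hexa-1,5-dien-3-yl prop-2-enoate
Product: 6 (6S)-6-[(E)-2-(tributylstannyl)ethenyl]-5,6-dihydro-2H-pyran-2-one
Conditions: Grubbs second-generation catalyst (5 mol %), CH2Cl2 (5 mM), reflux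
Reagents that add atoms: none
Why: Ring-closing metathesis of the two terminal olefins closes the six-membered enoate, while the bulky 1,2-disubstituted alkenylstannane should stay a spectator olefin.

Step 6
Reactants: 7 (S)-4-benzyl-3-propanoyl-1,3-oxazolidin-2-one; 8 3-bromoprop-1-yne
Product: 10 (S)-4-benzyl-3-[(2R)-2-methylpent-4-ynoyl]-1,3-oxazolidin-2-one, via sodium Z-enolate 9 (not isolated)
Conditions: NaHMDS, THF, −78 °C; then 8, −78 → −40 °C
Reagents that add atoms: none
Why: Evans asymmetric alkylation, in which the chelated Z-enolate is attacked on the face opposite the benzyl group, which should set the (R) centre (future C10).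

Step 7
Reactants: 10 (S)-4-benzyl-3-[(2R)-2-methylpent-4-ynoyl]-1,3-oxazolidin-2-one
Product: 11 (2R)-2-methylpent-4-yn-1-ol
Conditions: LiBH4, H2O (1 equiv), Et2O, 0 °C
Reagents that add atoms: none
Why: Reductive auxiliary cleavage with LiBH4 attacks the exocyclic imide carbonyl and should proceed without epimerisation.

Step 8
Reactants: 11 (2R)-2-methylpent-4-yn-1-ol
Product: 13 (2R,4E)-5-iodo-2,4-dimethylpent-4-en-1-ol, via alkenylalane 12 (not isolated)
Conditions: AlMe3 (3 equiv), Cp2ZrCl2 (20 mol %), CH2Cl2, 0 °C → rt; then I2, THF, −30 °C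
Reagents that add atoms: trimethylaluminium C[Al](C)C; iodine II
Why: Negishi zirconium-catalysed carboalumination adds Me–Al syn across the terminal alkyne (Me to the inner carbon), and iodinolysis with retention should give the E trisubstituted iodide (C12=C13).

Step 9
Reactants: 13 (2R,4E)-5-iodo-2,4-dimethylpent-4-en-1-ol
Product: 14 (2R,4E)-2,4-dimethyl-5-(4,4,5,5-tetramethyl-1,3,2-dioxaborolan-2-yl)pent-4-en-1-ol
Conditions: B2pin2, PdCl2(PPh3)2 (3 mol %), PPh3 (6 mol %), KOPh, toluene, 50 °C
Reagents that add atoms: bis(pinacolato)diboron CC1(C)OB(OC1(C)C)B1OC(C)(C)C(C)(C)O1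
Why: Miyaura borylation of an alkenyl iodide proceeds with retention of geometry and tolerates the free alcohol.

Step 10
Reactants: 14 (2R,4E)-2,4-dimethyl-5-(pinacolboryl)pent-4-en-1-ol
Product: 15 (2R,4E)-2,4-dimethyl-5-(4,4,5,5-tetramethyl-1,3,2-dioxaborolan-2-yl)pent-4-enal
Conditions: TEMPO (10 mol %), PhI(OAc)2, CH2Cl2, rt
Reagents that add atoms: none
Why: The oxoammonium (TEMPO/PhI(OAc)2) oxidation stops at the aldehyde and is non-basic, so the α-stereocentre should hold.

Step 11
Reactants: 15 (2R,4E)-2,4-dimethyl-5-(pinacolboryl)pent-4-enal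
Product: 16 2-[(1E,4R,5Z)-6-iodo-2,4-dimethylhepta-1,5-dienyl]-4,4,5,5-tetramethyl-1,3,2-dioxaborolane
Conditions: EtPPh3I, n-BuLi, THF, rt; I2, −78 °C; NaHMDS, −20 °C; then 15, −78 °C
Reagents that add atoms: ethyltriphenylphosphonium iodide CC[P+](c1ccccc1)(c1ccccc1)c1ccccc1.[I-]; iodine II
Why: Stork–Zhao-type Wittig olefination with the α-iodoethylidene ylide is kinetically controlled and should give the Z-iodoalkene (iodine cis to the chain, C8=C9), all strong base being consumed before the boronate aldehyde is added.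

Step 12
Reactants: 6 (6S)-6-[(E)-2-(tributylstannyl)ethenyl]-5,6-dihydro-2H-pyran-2-one; 16 iodide/boronate linchpin
Product: 17 (6S)-6-[(1E,3Z,5R,7E)-3,5,7-trimethyl-8-(4,4,5,5-tetramethyl-1,3,2-dioxaborolan-2-yl)octa-1,3,7-trienyl]-5,6-dihydro-2H-pyran-2-one
Conditions: Pd2(dba)3·CHCl3 (5 mol %), AsPh3 (20 mol %), CuI (10 mol %), DMF, rt → 40 °C, dark
Reagents that add atoms: none
Why: Stille coupling under neutral, base-free conditions joins C7 and C8 with retention of both olefin geometries, and the pinacol boronate should not transmetalate without base.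

Step 13
Reactants: 18 2-deoxy-L-ribose (2-deoxy-L-erythro-pentopyranose); 19 (E)-but-2-enal
Product: 20 3,4-O-[(E)-but-2-enylidene]-2-deoxy-L-erythro-pentopyranose
Conditions: PPTS (10 mol %), anhydrous MgSO4, DMF, rt
Reagents that add atoms: none
Why: In this acid-catalysed acetalisation only the cis-3,4-diol of the pyranose form can span a five-membered acetal, so the temporary pyranose ring secures the regiochemistry and the two sugar stereocentres (future C17 and C16) are untouched.

Step 14
Reactants: 20 3,4-O-[(E)-but-2-enylidene]-2-deoxy-L-erythro-pentopyranose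
Product: 21 [(4S,5R)-5-[(Z)-but-2-enyl]-2-[(E)-prop-1-enyl]-1,3-dioxolan-4-yl]methanol
Conditions: EtPPh3Br (3 equiv), KHMDS (2.9 equiv), THF, 0 °C; then 20, −78 °C → rt
Reagents that add atoms: ethyltriphenylphosphonium bromide CC[P+](c1ccccc1)(c1ccccc1)c1ccccc1.[Br-]
Why: Wittig olefination of the lactol through its hydroxy-aldehyde tautomer with the salt-free unstabilised ylide should give the Z-olefin C19=C20 and free the C15 hydroxyl.

Step 15
Reactants: 21 dioxolane alcohol
Product: 22 (4R,5R)-5-[(Z)-but-2-enyl]-2-[(E)-prop-1-enyl]-1,3-dioxolane-4-carbaldehyde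
Conditions: TEMPO (10 mol %), PhI(OAc)2, CH2Cl2, rt
Reagents that add atoms: none
Why: The oxoammonium oxidation of the primary alcohol is non-basic, so the cis-dioxolane α-stereocentre should not epimerise (only the descriptor changes, through priorities).

Step 16
Reactants: 22 dioxolane aldehyde
Product: 23 (4S,5R)-5-[(Z)-but-2-enyl]-4-[(E)-2-iodoethenyl]-2-[(E)-prop-1-enyl]-1,3-dioxolane
Conditions: CrCl2 (8 equiv), CHI3 (3 equiv), dioxane–THF (6:1), 0 °C → rt
Reagents that add atoms: iodoform IC(I)I
Why: In the Takai olefination the gem-dichromium reagent adds to the aldehyde and eliminates to the E-iodoalkene (C14=C15) under non-basic conditions that the acetal and C16 should tolerate.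

Step 17
Reactants: 23 (4S,5R)-5-[(Z)-but-2-enyl]-4-[(E)-2-iodoethenyl]-2-[(E)-prop-1-enyl]-1,3-dioxolane
Product: 26 (2R,3R,4R,6R)-6-[(1S,2E)-1-hydroxy-3-iodoprop-2-enyl]-3-methyl-2-[(E)-prop-1-enyl]oxan-4-yl acetate (propenyl, methyl, acetate and side chain all cis; methyl axial, acetate equatorial), via oxocarbenium ion 24 (not isolated), via oxan-4-yl cation 25 (not isolated)
Conditions: BF3·OEt2 (promoter), AcOH (10 equiv), CH2Cl2, −20 → 0 °C; aq NaHCO3
Reagents that add atoms: acetic acid CC(=O)O
Why: Prins cyclisation of a cyclic acetal: the acid opens the dioxolane reversibly, and departure of O16 from the acetal carbon C21 gives the (E)-oxocarbenium ion 24 (O17=C21, conjugated with the propenyl group), whose C21 is attacked by C20 of the Z-olefin to give the oxan-4-yl cation 25, which acetate captures at C19. The closest known reactions are the Lewis-acid Prins cyclisations of 4-allyl-1,3-dioxanes and of α-acetoxy ethers of homoallylic alcohols with BF3·OEt2/AcOH. The oxane closes in the 6-endo-trig mode through a chair, and the new ring bond is C20–C21. C17 from the sugar controls everything: its C16 side chain sits equatorial, which forces the propenyl group at C21 equatorial (2,6-cis), the Z geometry of the olefin places the C20 methyl axial and cis to the propenyl group, and acetate adds equatorially at C19, anti to the forming C20–C21 bond, which gives the 19-epimer on purpose (inverted in step 20). The step needs regioselective use of the two acetal oxygens and chemoselective use of one of four olefins: opening is reversible and only the O17 ion has an olefin within homoallylic chair reach, whereas the O16 ion is destabilised by the iodovinyl group and could only close 6-exo to an unstabilised exocyclic cation, and the iodoalkene and the propenyl group are too electron-poor or wrongly placed to compete. A 2-oxonia-Cope leak is uphill because it would trade the conjugated oxocarbenium ion for a non-conjugated, α-oxygenated one, so C17 should not be scrambled.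

Step 18
Reactants: 26 oxane acetate with free C16–OH
Product: 27 (2R,3R,4R,6R)-6-[(1S,2E)-1-(tert-butyldimethylsilyloxy)-3-iodoprop-2-enyl]-3-methyl-2-[(E)-prop-1-enyl]oxan-4-yl acetate
Conditions: TBSOTf, 2,6-lutidine, CH2Cl2, 0 °C
Reagents that add atoms: tert-butyldimethylsilyl triflate CC(C)(C)[Si](C)(C)OS(=O)(=O)C(F)(F)F
Why: Silyl ether formation at the only free hydroxyl (C16) differentiates the two oxygens, and acetate and iodoalkene are inert to the conditions.

Step 19
Reactants: 27 silyl ether acetate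
Product: 28 (2R,3R,4R,6R)-6-[(1S,2E)-1-(tert-butyldimethylsilyloxy)-3-iodoprop-2-enyl]-3-methyl-2-[(E)-prop-1-enyl]oxan-4-ol (equatorial OH)
Conditions: K2CO3 (20 mol %), MeOH, rt
Reagents that add atoms: none
Why: Base-catalysed transesterification removes the acetate without touching the C–O bond at C19 or the TBS ether.

Step 20
Reactants: 28 equatorial C19 alcohol
Product: 29 (2R,3R,4S,6R)-6-[(1S,2E)-1-(tert-butyldimethylsilyloxy)-3-iodoprop-2-enyl]-3-methyl-2-[(E)-prop-1-enyl]oxan-4-yl 4-nitrobenzoate (axial ester)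
Conditions: PPh3, DIAD, 4-nitrobenzoic acid, toluene, 0 °C → rt
Reagents that add atoms: 4-nitrobenzoic acid O=C(O)c1ccc(cc1)[N+](=O)[O-]
Why: In the Mitsunobu inversion the carboxylate displaces the equatorial oxyphosphonium group by SN2 along the axial trajectory on the face opposite the axial C20 methyl, which should set the required (19S) centre, while an equatorial leaving group has no antiperiplanar hydrogen for E2.

Step 21
Reactants: 29 axial 4-nitrobenzoate
Product: 30 (2R,3R,4S,6R)-6-[(1S,2E)-1-(tert-butyldimethylsilyloxy)-3-iodoprop-2-enyl]-3-methyl-2-[(E)-prop-1-enyl]oxan-4-ol (axial OH)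
Conditions: K2CO3 (20 mol %), MeOH, rt
Reagents that add atoms: none
Why: Transesterification cleaves the activated aryl ester at the acyl carbon, so C19 keeps its new configuration.

Step 22
Reactants: 17 lactone trienyl boronate; 30 oxane iodide
Product: 31 16-O-TBS ether of the target
Conditions: Pd(PPh3)4 (10 mol %), TlOEt (1.8 equiv), THF–H2O (3:1), degassed, rt
Reagents that add atoms: none
Why: The thallium-accelerated Suzuki–Miyaura coupling joins C13 and C14 with retention of both alkene geometries and should be fast enough at room temperature to spare the enoate lactone and the free C19 alcohol.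

Step 23
Reactants: 31 16-O-TBS ether of the target
Product: 32 target, (6S)-6-[(1E,3Z,5R,7E,9E,11S)-11-hydroxy-11-[(2R,4S,5R,6R)-4-hydroxy-5-methyl-6-[(E)-prop-1-enyl]oxan-2-yl]-3,5,7-trimethylundeca-1,3,7,9-tetraenyl]-5,6-dihydro-2H-pyran-2-one
Conditions: HF·pyridine, pyridine, THF, 0 °C → rt
Reagents that add atoms: none
Why: Buffered fluoride desilylation attacks silicon only, so the dienylic C16–O bond, the polyene and the lactone should survive.

**Compound list**
1 | prop-2-yn-1-ol | C#CCO | starting material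
2 | (E)-3-(tributylstannyl)prop-2-en-1-ol | CCCC[Sn](CCCC)(CCCC)/C=C/CO | intermediate
3 | (E)-3-(tributylstannyl)prop-2-enal | CCCC[Sn](CCCC)(CCCC)/C=C/C=O | intermediate
4 | (1E,3S)-1-(tributylstannyl)hexa-1,5-dien-3-ol | CCCC[Sn](CCCC)(CCCC)/C=C/[C@@H](O)CC=C | intermediate
5 | (1E,3S)-1-(tributylstannyl)hexa-1,5-dien-3-yl prop-2-enoate | CCCC[Sn](CCCC)(CCCC)/C=C/[C@@H](OC(=O)C=C)CC=C | intermediate
6 | (6S)-6-[(E)-2-(tributylstannyl)ethenyl]-5,6-dihydro-2H-pyran-2-one | CCCC[Sn](CCCC)(CCCC)/C=C/[C@@H]1CC=CC(=O)O1 | intermediate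
7 | (S)-4-benzyl-3-propanoyl-1,3-oxazolidin-2-one | CCC(=O)N1[C@@H](Cc2ccccc2)COC1=O | starting material
8 | 3-bromoprop-1-yne | C#CCBr | starting material
9 | sodium Z-enolate of 7 | C/C=C(\[O-])N1[C@@H](Cc2ccccc2)COC1=O.[Na+] | intermediate
10 | (S)-4-benzyl-3-[(2R)-2-methylpent-4-ynoyl]-1,3-oxazolidin-2-one | C#CC[C@@H](C)C(=O)N1[C@@H](Cc2ccccc2)COC1=O | intermediate
11 | (2R)-2-methylpent-4-yn-1-ol | C#CC[C@@H](C)CO | intermediate
12 | (E)-alkenyl(dimethyl)alane, O-dimethylaluminium alkoxide | C[Al](C)/C=C(\C)C[C@@H](C)CO[Al](C)C | intermediate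
13 | (2R,4E)-5-iodo-2,4-dimethylpent-4-en-1-ol | I/C=C(\C)C[C@@H](C)CO | intermediate
14 | (2R,4E)-2,4-dimethyl-5-(pinacolboryl)pent-4-en-1-ol | CC1(C)OB(OC1(C)C)/C=C(\C)C[C@@H](C)CO | intermediate
15 | (2R,4E)-2,4-dimethyl-5-(pinacolboryl)pent-4-enal | CC1(C)OB(OC1(C)C)/C=C(\C)C[C@@H](C)C=O | intermediate
16 | 2-[(1E,4R,5Z)-6-iodo-2,4-dimethylhepta-1,5-dienyl]-4,4,5,5-tetramethyl-1,3,2-dioxaborolane | CC1(C)OB(OC1(C)C)/C=C(\C)C[C@@H](C)/C=C(C)\I | intermediate
17 | (6S)-6-[(1E,3Z,5R,7E)-3,5,7-trimethyl-8-(pinacolboryl)octa-1,3,7-trienyl]-5,6-dihydro-2H-pyran-2-one | CC1(C)OB(OC1(C)C)/C=C(\C)C[C@@H](C)/C=C(C)\C=C\[C@@H]2CC=CC(=O)O2 | intermediate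
18 | 2-deoxy-L-ribose (pyranose form; open form (3R,4S)-3,4,5-trihydroxypentanal) | O[C@@H]1CC(O)OC[C@@H]1O | starting material
19 | (E)-but-2-enal (crotonaldehyde) | C/C=C/C=O | starting material
20 | 3,4-O-[(E)-but-2-enylidene]-2-deoxy-L-erythro-pentopyranose | C/C=C/C1O[C@@H]2CC(O)OC[C@@H]2O1 | intermediate
21 | [(4S,5R)-5-[(Z)-but-2-enyl]-2-[(E)-prop-1-enyl]-1,3-dioxolan-4-yl]methanol | C/C=C/C1O[C@@H]([C@@H](O1)CO)C/C=C\C | intermediate
22 | (4R,5R)-5-[(Z)-but-2-enyl]-2-[(E)-prop-1-enyl]-1,3-dioxolane-4-carbaldehyde | C/C=C/C1O[C@@H]([C@@H](O1)C=O)C/C=C\C | intermediate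
23 | (4S,5R)-5-[(Z)-but-2-enyl]-4-[(E)-2-iodoethenyl]-2-[(E)-prop-1-enyl]-1,3-dioxolane | C/C=C/C1O[C@@H]([C@@H](O1)/C=C/I)C/C=C\C | intermediate
24 | O17=C21 oxocarbenium ion with free C16–OH | C/C=C/C=[O+][C@@H]([C@@H](O)/C=C/I)C/C=C\C | intermediate
25 | 2,6-cis-3-methyl-oxan-4-yl cation | C/C=C/[C@H]1O[C@@H]([C@@H](O)/C=C/I)C[CH+][C@H]1C | intermediate
26 | (2R,3R,4R,6R)-6-[(1S,2E)-1-hydroxy-3-iodoprop-2-enyl]-3-methyl-2-[(E)-prop-1-enyl]oxan-4-yl acetate | C/C=C/[C@H]1O[C@@H]([C@@H](O)/C=C/I)C[C@@H](OC(C)=O)[C@H]1C | intermediate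
27 | 16-O-TBS ether of 26 | C/C=C/[C@H]1O[C@@H]([C@@H](O[Si](C)(C)C(C)(C)C)/C=C/I)C[C@@H](OC(C)=O)[C@H]1C | intermediate
28 | (2R,3R,4R,6R)-6-[(1S,2E)-1-(TBSO)-3-iodoprop-2-enyl]-3-methyl-2-[(E)-prop-1-enyl]oxan-4-ol (equatorial OH) | C/C=C/[C@H]1O[C@@H]([C@@H](O[Si](C)(C)C(C)(C)C)/C=C/I)C[C@@H](O)[C@H]1C | intermediate
29 | (2R,3R,4S,6R)-6-[(1S,2E)-1-(TBSO)-3-iodoprop-2-enyl]-3-methyl-2-[(E)-prop-1-enyl]oxan-4-yl 4-nitrobenzoate (axial ester) | C/C=C/[C@H]1O[C@@H]([C@@H](O[Si](C)(C)C(C)(C)C)/C=C/I)C[C@H](OC(=O)c2ccc(cc2)[N+](=O)[O-])[C@H]1C | intermediate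
30 | (2R,3R,4S,6R)-6-[(1S,2E)-1-(TBSO)-3-iodoprop-2-enyl]-3-methyl-2-[(E)-prop-1-enyl]oxan-4-ol (axial OH) | C/C=C/[C@H]1O[C@@H]([C@@H](O[Si](C)(C)C(C)(C)C)/C=C/I)C[C@H](O)[C@H]1C | intermediate
31 | 16-O-TBS ether of the target | C/C=C/[C@H]1O[C@@H]([C@@H](O[Si](C)(C)C(C)(C)C)/C=C/C=C(\C)C[C@@H](C)/C=C(C)\C=C\[C@@H]2CC=CC(=O)O2)C[C@H](O)[C@H]1C | intermediate
32 | target (5S,10R,16S,17R,19S,20R,21R) | C/C=C/[C@H]1O[C@@H]([C@@H](O)/C=C/C=C(\C)C[C@@H](C)/C=C(C)\C=C\[C@@H]2CC=CC(=O)O2)C[C@H](O)[C@H]1C | target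

**Totals**
Total step count: 23.
Longest linear sequence: 11 steps (18 → 32, steps 13–23).

**Steps most likely to fail**

Step 17. The acetal may open persistently towards the O16 oxocarbenium ion and close in the 6-exo mode. Alternatively, the stabilised conjugated ion may react too slowly, so that proton loss and acetal cleavage take over.
Fallback (from 23, back at 26): O16 is taken out of play at the ketone oxidation level.
- The acetal of 23 is hydrolysed (80% aq AcOH) to (1E,3S,4R,6Z)-1-iodoocta-1,6-diene-3,4-diol F1.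
- MnO2 oxidises only the allylic C16 carbinol, giving (1E,4R,6Z)-4-hydroxy-1-iodoocta-1,6-dien-3-one F2.
- O17–H is now the only hydroxyl, so an ordinary bimolecular Prins cyclisation with 19 (BF3·OEt2, AcOH) can pass only through the O17 oxocarbenium ion. It should give (2R,3R,4R,6R)-6-[(E)-3-iodoprop-2-enoyl]-3-methyl-2-[(E)-prop-1-enyl]oxan-4-yl acetate F3.
- Chelation-controlled 1,2-reduction (Zn(BH4)2, Et2O, −30 °C, zinc bridging O17 and the C16 carbonyl) should give the 16,17-anti carbinol 26.

Step 11. Partial loss of iodine from the ylide, low conversion of the α-branched aldehyde, erosion of the Z selectivity and attack of residual base on the boronate can all lower the outcome.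
Fallback (from 15, back at 17): the halogen is installed first and the methyl group second.
- Dibromo-olefination of 15 (CBr4, PPh3, 2,6-lutidine) gives 2-[(1E,4R)-6,6-dibromo-2,4-dimethylhexa-1,5-dienyl]-4,4,5,5-tetramethyl-1,3,2-dioxaborolane F4.
- Palladium-catalysed trans-selective Negishi mono-methylation (Me2Zn, PdCl2(DPEphos)) replaces only the bromide trans to the chain. This gives 2-[(1E,4R,5Z)-6-bromo-2,4-dimethylhepta-1,5-dienyl]-4,4,5,5-tetramethyl-1,3,2-dioxaborolane F5.
- F5 is coupled with 6 by the Stille reaction of step 12 to give 17.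

Step 20. Displacement at a ring carbon flanked by a branched centre may be slow. Elimination to a dihydropyran or acyl transfer with retention could then compete.

**Further compounds**
F1 | step 17 | (1E,3S,4R,6Z)-1-iodoocta-1,6-diene-3,4-diol | O[C@@H]([C@@H](O)/C=C/I)C/C=C\C
F2 | step 17 | (1E,4R,6Z)-4-hydroxy-1-iodoocta-1,6-dien-3-one | O[C@@H](C(=O)/C=C/I)C/C=C\C
F3 | step 17 | (2R,3R,4R,6R)-6-[(E)-3-iodoprop-2-enoyl]-3-methyl-2-[(E)-prop-1-enyl]oxan-4-yl acetate | C/C=C/[C@H]1O[C@@H](C(=O)/C=C/I)C[C@@H](OC(C)=O)[C@H]1C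
F4 | step 11 | 2-[(1E,4R)-6,6-dibromo-2,4-dimethylhexa-1,5-dienyl]-4,4,5,5-tetramethyl-1,3,2-dioxaborolane | CC1(C)OB(OC1(C)C)/C=C(\C)C[C@@H](C)C=C(Br)Br
F5 | step 11 | 2-[(1E,4R,5Z)-6-bromo-2,4-dimethylhepta-1,5-dienyl]-4,4,5,5-tetramethyl-1,3,2-dioxaborolane | CC1(C)OB(OC1(C)C)/C=C(\C)C[C@@H](C)/C=C(C)\Br
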